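If the south flask is to be run again, it helps to know what can be watched in it besides J and L, so a short meeting went through the earlier runs.

| flask | D | G | temperature | remark | time |
|---|---|---|---|---|---|
| alder | 1 M | 1.8 M | 85 °C | run made earlier |  |
| ash | 2.2 M | 1.8 M | 110 °C | run made earlier |  |
| maple | 1.5 M | 2.7 M | 85 °C | run made earlier |  |
| south-east | 1.5 M | 1.80 M | 110 °C |  | 40 min |
| south | 1.5 M | 1.80 M |  | at 90 °C until 8.0 min, from then on at 130 °C | 40 min |
| north-west | 1.5 M | 1.80 M | 130 °C |  | 40 min |
| south-west | 1.5 M | 1.80 M | 90 °C |  | 40 min |

- alder (time / min: J / %, L / %): 15.0: 0.4, 0.9; 40.0: 1.4, 0.3; 60.0: 3.2, 0; 90.0: 7.3, 2.1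
- ash (time / min: J / %, L / %): 4.00: 1.4, 0; 12.0: 8.0, 0.6; 20.0: 15.3, 2.6; 30.0: 25.7, 3.5
- maple (time / min: J / %, L / %): 8.00: 0, 0; 20.0: 0, 0; 50.0: 4.5, 0; 90.0: 9.2, 1.5

(scatter of a reading: 1 percentage point)

- the earlier runs were read with a standard deviation of 1 percentage point
- a reading or a percentage of J counts all its forms, free or not

* the flask that comes out highest in share of J in all that became J or L, or "all alike" when all lie within 1.5 percentage points (south-east / south / north-west / south-west / all alike)
* share of J in all that became J or L, south-east
* share of J in all that became J or L, south
* share of J in all that became J or L, north-west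
* share of J in all that became J or L, south-west

The first speaker noted that J comes with a lag: the maple run read 0 % at 20.0 min and 4.5 % at 50.0 min. She took this to mean that something may stand between D and J, so the D lost may be more than J and L together show.

The second speaker therefore proposed a balance of the reagent charged in the smaller amount, the limiting reagent, which in south is D, at 1.5 M against 1.80 M of G. Assuming that one G goes with each D that reacts, he divided the two charges and got 83.3 %. He named this the G toll, the part of its own charge that G loses when the whole D charge has reacted. So, he argued, the G left in south is one minus the toll times the part of D lost, and it should not fall below 16.7 % of its charge.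

The first speaker added that readings of J and L enter this balance as a low estimate of what has reacted. In the ash run at 30.0 min, J and L together read 29.2 % of the D charged, which on the same assumption, and within the scatter of the readings, comes to about 35.7 % of the G charged there, and more if something stands in between. The meeting committed its own reckoning to G and gave no figure for the shares.

The forecast gave 87 % for south-east, 88.5 % for south, 89 % for north-west and 84 % for south-west, chose north-west, and judged that “The temperature effect is weak”.

The flasks gave 87.9 % in south-east, 86.0 % in south, 86.5 % in north-west and 91.2 % in south-west, so south-west came out highest.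

    Z ⇌ L (K = 2.50, k = 0.00740 min⁻¹, Ea = 128 kJ mol⁻¹, ΔH = −16.0 kJ mol⁻¹)
    Z ⇌ J (K = 2.60, k = 0.0650 min⁻¹, Ea = 116 kJ mol⁻¹, ΔH = 3.00 kJ mol⁻¹)
    X ⇌ J, rate k3*(cs3 - [J]) while solid is left; crystals form when [J] > cs3 (solubility = 0.180 M, k = 1.10 min⁻¹)
    D + G → Z + Q (k = 0.0170 L mol⁻¹ min⁻¹, Ea = 78.0 kJ mol⁻¹)
    (constants at 110 °C)

In south at 40.0 min, 18 % of the D charged is left, so the toll reckons G at 31.7 % of its charge, and 32 % stands there. In the neighbour of south charged with 0.72 M of G, G is the smaller charge, so the division turns over: its 14 % of G left at the end reckons D at 58.7 %, and 59 % stands there. In south at the end, Z, the species formed on the way, has a half-life of 1.8 min by the forward step to J against 13 min by the forward loss to L, a ratio of forward rates of 7.3. In south, Z and L, relaxing both ways at 130 °C, have a half-life of 8.43 min by this step alone, short against the run's 40 min.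

The numbers in the tables were computed for substances that don't exist; the scatter is artificial.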